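The nine-membered ring is numbered C1–C9 (C1 bears the saturated formyl group, C2 the conjugated one, C8 the acetate, C9 the side chain). Everything rests on the C1–C9 bond. The key step exploits the 1,5-relationship between C8 and the formyl carbon on C2: tied through oxygen they form a six-membered lactone whose C3–C4 bond is C9–C1. A tethered ortho ester Claisen rearrangement of a 2,5-bis(alkylidene)-1,3-dioxane (from a glyceraldehyde-derived 2-alkylidenepropane-1,3-diol and an (S)-citronellic ortho ester) closes this lactone, forms C1–C9, sets both stereocentres and leaves the 1,1-disubstituted alkene that later closes the ring by metathesis at C2=C3.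

Key step: step 6

Remark: the two hydroxymethyl arms of diol 5 are identical, so no alkene geometry has to be set before the key step; intermediates 11 and 12 are taken as mixtures at the ortho ester carbon and at the ketene acetal double bond.

**Step 1**
Reactants: 1 (R)-solketal
Product: 2 (S)-glyceraldehyde acetonide, (4S)-2,2-dimethyl-1,3-dioxolane-4-carbaldehyde
Conditions: TEMPO (10 mol%), PhI(OAc)2, CH2Cl2, rt; used crude
Reagents that add atoms: none
Why: Oxoammonium oxidation of a primary alcohol stops at the aldehyde under neutral conditions and leaves the stereocentre untouched (the descriptor changes from R to S by the priority rules only).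

**Step 2**
Reactants: 2 (S)-glyceraldehyde acetonide; 3 diethyl malonate
Product: 4 diethyl 2-{[(4R)-2,2-dimethyl-1,3-dioxolan-4-yl]methylidene}propanedioate
Conditions: piperidine (cat.), AcOH (cat.), 4 Å MS, CH2Cl2, 0 °C to rt
Reagents that add atoms: none
Why: Knoevenagel condensation under buffered amine catalysis should give the alkylidene malonate without epimerising the α-alkoxy centre.

**Step 3**
Reactants: 4 alkylidene malonate
Product: 5 2-{[(4R)-2,2-dimethyl-1,3-dioxolan-4-yl]methylidene}propane-1,3-diol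
Conditions: (i-Bu)2AlH (4.5 equiv), CH2Cl2, −78 to 0 °C; aq. potassium sodium tartrate
Reagents that add atoms: none
Why: Exhaustive 1,2-reduction of both conjugated esters by the aluminium hydride at low temperature should give the 2-alkylidene-1,3-diol.

**Step 4**
Reactants: 6 (S)-citronellic acid
Product: 8 (3S)-3,7-dimethyloct-6-enamide, via acyl imidazolide 7 (not isolated)
Conditions: 1,1′-carbonyldiimidazole, THF, rt; then aq. NH3, 0 °C to rt
Reagents that add atoms: ammonia, N
Why: Acyl imidazolide activation followed by ammonolysis is a standard primary amide synthesis that leaves the alkene and the β-stereocentre alone.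

**Step 5**
Reactants: 8 (3S)-3,7-dimethyloct-6-enamide
Product: 10 (6S)-8,8,8-trimethoxy-2,6-dimethyloct-2-ene (trimethyl ortho ester of 6), via imidate salt 9 (not isolated)
Conditions: Me3O+ BF4−, CH2Cl2, rt; then MeOH, hexane, rt
Reagents that add atoms: trimethyloxonium tetrafluoroborate, C[O+](C)C.F[B-](F)(F)F; methanol, CO
Why: O-Methylation of the primary amide gives the imidate salt, and its alcoholysis is the second stage of a Pinner ortho ester synthesis, here without hydrogen chloride that could add to the alkene.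

**Step 6**
Reactants: 5 2-alkylidenepropane-1,3-diol; 10 trimethyl ortho ester
Product: 13 (3R,4R)-4-[(4R)-2,2-dimethyl-1,3-dioxolan-4-yl]-5-methylidene-3-[(2S)-6-methylhept-5-en-2-yl]oxan-2-one, via cyclic ortho ester 11 (not isolated), via cyclic ketene acetal 12 (not isolated)
Conditions: t-BuCO2H (5 mol%), o-xylene, 110 to 150 °C, MeOH distilled off; then DBU (0.2 equiv), 80 °C
Reagents that add atoms: none
Why: Proposed new method: acid-catalysed exchange gives cyclic ortho ester 11, loss of methanol gives the 2,5-bis(alkylidene)-1,3-dioxane 12, and its [3,3]-sigmatropic shift through a boat, bicyclo[2.2.2]octane-like transition state joins the ketene acetal carbon (C9) to the alkylidene carbon (C1) as one allylic C–O bond breaks. The closest known reactions are the Johnson–Claisen rearrangement of (Z)-but-2-ene-1,4-diols with ortho esters to β-vinyl-γ-butyrolactones via cyclic ketene acetals, the ring-forming Claisen rearrangement of vinyl-substituted cyclic ketene acetals to medium-ring lactones, and the boat Cope rearrangement of 1,4-dimethylidenecyclohexane; a ketene acetal is an accelerated Claisen substrate, so the boat penalty of a few kcal/mol should be affordable at 150 °C. The six-membered lactone is closed by the sigmatropic C–C bond formation itself (a concerted, formally 6-endo SN2′-type delivery of C9 to C1), the untouched dioxane oxygen becoming the ring oxygen and the cleaved arm the exocyclic methylidene. C1 is controlled by the dioxolane stereocentre: allylic 1,3-strain with the cis ring CH2 holds its C–H in the alkene plane and the new bond is expected anti to the allylic C–O bond, as in conjugate additions and sigmatropic rearrangements of glyceraldehyde-derived γ-alkoxy alkenes. C9 is set trans to the C1 substituent because the two substituents avoid eclipsing across the forming bond in the boat, and the lactone α-centre is in any case equilibrated to the trans isomer by DBU; the side-chain centre comes unchanged from 10. The step needs the cyclic rather than a ring-opened ketene acetal and bond formation at the alkylidene CH only: removal of methanol keeps both ring oxygens on the acetal carbon, the two CH2–O arms are equivalent so either may break, and the CH terminus is the only atom that can reach C9 in a six-membered array.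

**Step 7**
Reactants: 13 lactone
Product: 14 (2R,3R)-3-[(4R)-2,2-dimethyl-1,3-dioxolan-4-yl]-4-(hydroxymethyl)-N-methoxy-N-methyl-2-[(2S)-6-methylhept-5-en-2-yl]pent-4-enamide
Conditions: MeNH(OMe)·HCl, Me3Al, CH2Cl2, 0 °C to rt
Reagents that add atoms: N,O-dimethylhydroxylamine hydrochloride, CNOC.Cl
Why: Aluminium amide aminolysis (Weinreb amide formation) should open the lactone at the acyl carbon without epimerising C9 and free the allylic hydroxymethyl group.

**Step 8**
Reactants: 14 hydroxy Weinreb amide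
Product: 15 (2R,3R)-3-[(4R)-2,2-dimethyl-1,3-dioxolan-4-yl]-N-methoxy-N-methyl-2-[(2S)-6-methylhept-5-en-2-yl]-4-{[(triethylsilyl)oxy]methyl}pent-4-enamide
Conditions: Et3SiCl, imidazole, CH2Cl2, 0 °C
Reagents that add atoms: chlorotriethylsilane, CC[Si](Cl)(CC)CC
Why: Silylation of the primary allylic alcohol prevents relactonisation and masks the future C2 formyl carbon.

**Step 9**
Reactants: 15 silylated Weinreb amide
Product: 16 (2R,3R)-3-[(4R)-2,2-dimethyl-1,3-dioxolan-4-yl]-2-[(2S)-6-methylhept-5-en-2-yl]-4-{[(triethylsilyl)oxy]methyl}pent-4-enal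
Conditions: (i-Bu)2AlH, THF, −78 °C; aq. potassium sodium tartrate
Reagents that add atoms: none
Why: The chelated tetrahedral intermediate of a Weinreb amide releases the aldehyde only on work-up, so reduction should stop at the C8 aldehyde without epimerising C9.

**Step 10**
Reactants: 16 aldehyde
Product: 17 (4R,5R,6R)-6-[(4R)-2,2-dimethyl-1,3-dioxolan-4-yl]-5-[(2S)-6-methylhept-5-en-2-yl]-7-{[(triethylsilyl)oxy]methyl}oct-7-en-1-yn-4-ol
Conditions: allenylboronic acid pinacol ester (1.5 equiv), (R)-TRIP [(R)-3,3′-bis(2,4,6-triisopropylphenyl)-1,1′-binaphthyl-2,2′-diyl hydrogen phosphate, 10 mol%], 4 Å MS, toluene, 0 °C to rt; aq. NaHCO3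
Reagents that add atoms: allenylboronic acid pinacol ester, C=C=CB1OC(C)(C)C(C)(C)O1
Why: Brønsted acid-catalysed propargylation passes through a closed six-membered transition state with allenyl-to-propargyl transposition, and the chiral phosphate is expected to override the weak Felkin–Anh bias of the α-branched aldehyde and set the C8 carbinol as R.

**Step 11**
Reactants: 17 homopropargylic alcohol
Product: 19 (3R,4R,5R,7E)-3-[(4R)-2,2-dimethyl-1,3-dioxolan-4-yl]-7-methyl-4-[(2S)-6-methylhept-5-en-2-yl]-2-{[(triethylsilyl)oxy]methyl}undeca-1,7,10-trien-5-ol, via alkenylalane 18 (not isolated)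
Conditions: Me3Al (3.5 equiv), Cp2ZrCl2 (0.3 equiv), CH2Cl2, 0 °C to rt; then allyl bromide, Pd(PPh3)4 (5 mol%), THF, rt
Reagents that add atoms: trimethylaluminium, C[Al](C)C; allyl bromide, C=CCBr
Why: Negishi carboalumination adds methyl and aluminium syn across the terminal alkyne (methyl to the internal carbon C6), and palladium-catalysed allylation of the alkenylalane with retention should give the (E)-C5=C6 alkene of the skipped diene.

**Step 12**
Reactants: 19 trienol
Product: 20 (1R,3E,6E,8R,9R)-8-[(4R)-2,2-dimethyl-1,3-dioxolan-4-yl]-3-methyl-9-[(2S)-6-methylhept-5-en-2-yl]-7-{[(triethylsilyl)oxy]methyl}cyclonona-3,6-dien-1-ol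
Conditions: RuCl2(H2IMes)(=CH-C6H4-2-OiPr) (second-generation Hoveyda–Grubbs catalyst, 10 mol%), toluene (1 mM), 80 °C, argon sparge
Reagents that add atoms: none
Why: Ring-closing metathesis between the monosubstituted and the 1,1-disubstituted alkene releases ethene; only the geometry with C1 and C4 cis across C2=C3 fits a nine-membered ring, and the rigid (E)-C5=C6 alkene with three contiguous branch points should pre-organise the chain.

**Step 13**
Reactants: 20 cyclononadienol
Product: 21 (1R,3E,6E,8R,9R)-8-[(4R)-2,2-dimethyl-1,3-dioxolan-4-yl]-3-methyl-9-[(2S)-6-methylhept-5-en-2-yl]-7-{[(triethylsilyl)oxy]methyl}cyclonona-3,6-dien-1-yl acetate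
Conditions: Ac2O, pyridine, DMAP (cat.), CH2Cl2, rt
Reagents that add atoms: acetic anhydride, CC(=O)OC(C)=O
Why: DMAP-catalysed acetylation of the only free hydroxyl installs the C8 acetate.

**Step 14**
Reactants: 21 acetate
Product: 22 (1E,4E,7R,8R,9R)-7-(acetyloxy)-9-[(4R)-2,2-dimethyl-1,3-dioxolan-4-yl]-5-methyl-8-[(2S)-6-methylhept-5-en-2-yl]cyclonona-1,4-diene-1-carbaldehyde
Conditions: (COCl)2, DMSO, CH2Cl2, −78 to −30 °C; then Et3N, −78 °C to rt
Reagents that add atoms: none
Why: Under Swern conditions a primary triethylsilyl ether is cleaved by the chlorosulfonium salt and oxidised directly, which should give the conjugated C2 aldehyde without a separate deprotection.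

**Step 15**
Reactants: 22 enal
Product: 23 (1R,2E,5E,8R,9R)-8-(acetyloxy)-6-methyl-9-[(2S)-6-methylhept-5-en-2-yl]cyclonona-2,5-diene-1,2-dicarbaldehyde (target)
Conditions: H5IO6, EtOAc, 0 °C to rt
Reagents that add atoms: none
Why: Periodic acid hydrolyses the terminal acetonide and cleaves the resulting 1,2-diol in one pot, unveiling the C1 formyl group; no base is present, so C1 should keep its configuration.

**Compound list**

1 | (R)-solketal, [(4R)-2,2-dimethyl-1,3-dioxolan-4-yl]methanol | OC[C@@H]1COC(C)(C)O1 | starting material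
2 | (S)-glyceraldehyde acetonide, (4S)-2,2-dimethyl-1,3-dioxolane-4-carbaldehyde | O=C[C@@H]1COC(C)(C)O1 | intermediate
3 | diethyl malonate | CCOC(=O)CC(=O)OCC | starting material
4 | diethyl 2-{[(4R)-2,2-dimethyl-1,3-dioxolan-4-yl]methylidene}propanedioate | CCOC(=O)C(C(=O)OCC)=C[C@@H]1COC(C)(C)O1 | intermediate
5 | 2-{[(4R)-2,2-dimethyl-1,3-dioxolan-4-yl]methylidene}propane-1,3-diol | OCC(CO)=C[C@@H]1COC(C)(C)O1 | intermediate
6 | (S)-citronellic acid, (3S)-3,7-dimethyloct-6-enoic acid | OC(=O)C[C@@H](C)CCC=C(C)C | starting material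
7 | 1-[(3S)-3,7-dimethyloct-6-enoyl]-1H-imidazole | O=C(C[C@@H](C)CCC=C(C)C)n1ccnc1 | intermediate (not isolated)
8 | (3S)-3,7-dimethyloct-6-enamide | NC(=O)C[C@@H](C)CCC=C(C)C | intermediate
9 | methyl (3S)-3,7-dimethyloct-6-enimidate hydrotetrafluoroborate | COC(=[NH2+])C[C@@H](C)CCC=C(C)C.F[B-](F)(F)F | intermediate (not isolated)
10 | (6S)-8,8,8-trimethoxy-2,6-dimethyloct-2-ene | COC(OC)(OC)C[C@@H](C)CCC=C(C)C | intermediate
11 | 2-[(2S)-2,6-dimethylhept-5-en-1-yl]-5-{[(4R)-2,2-dimethyl-1,3-dioxolan-4-yl]methylidene}-2-methoxy-1,3-dioxane (mixture at C2) | COC1(C[C@@H](C)CCC=C(C)C)OCC(=C[C@@H]2COC(C)(C)O2)CO1 | intermediate (not isolated)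
12 | 2-[(2S)-2,6-dimethylhept-5-en-1-ylidene]-5-{[(4R)-2,2-dimethyl-1,3-dioxolan-4-yl]methylidene}-1,3-dioxane (both ketene acetal geometries) | CC(C)=CCC[C@H](C)C=C1OCC(=C[C@@H]2COC(C)(C)O2)CO1 | intermediate (not isolated)
13 | (3R,4R)-4-[(4R)-2,2-dimethyl-1,3-dioxolan-4-yl]-5-methylidene-3-[(2S)-6-methylhept-5-en-2-yl]oxan-2-one | O=C1OCC(=C)[C@H]([C@@H]2COC(C)(C)O2)[C@H]1[C@@H](C)CCC=C(C)C | intermediate
14 | (2R,3R)-3-[(4R)-2,2-dimethyl-1,3-dioxolan-4-yl]-4-(hydroxymethyl)-N-methoxy-N-methyl-2-[(2S)-6-methylhept-5-en-2-yl]pent-4-enamide | OCC(=C)[C@H]([C@@H]1COC(C)(C)O1)[C@H](C(=O)N(C)OC)[C@@H](C)CCC=C(C)C | intermediate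
15 | (2R,3R)-3-[(4R)-2,2-dimethyl-1,3-dioxolan-4-yl]-N-methoxy-N-methyl-2-[(2S)-6-methylhept-5-en-2-yl]-4-{[(triethylsilyl)oxy]methyl}pent-4-enamide | CC[Si](CC)(CC)OCC(=C)[C@H]([C@@H]1COC(C)(C)O1)[C@H](C(=O)N(C)OC)[C@@H](C)CCC=C(C)C | intermediate
16 | (2R,3R)-3-[(4R)-2,2-dimethyl-1,3-dioxolan-4-yl]-2-[(2S)-6-methylhept-5-en-2-yl]-4-{[(triethylsilyl)oxy]methyl}pent-4-enal | CC[Si](CC)(CC)OCC(=C)[C@H]([C@@H]1COC(C)(C)O1)[C@H](C=O)[C@@H](C)CCC=C(C)C | intermediate
17 | (4R,5R,6R)-6-[(4R)-2,2-dimethyl-1,3-dioxolan-4-yl]-5-[(2S)-6-methylhept-5-en-2-yl]-7-{[(triethylsilyl)oxy]methyl}oct-7-en-1-yn-4-ol | CC[Si](CC)(CC)OCC(=C)[C@H]([C@@H]1COC(C)(C)O1)[C@H]([C@H](O)CC#C)[C@@H](C)CCC=C(C)C | intermediate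
18 | (E)-alkenyl(dimethyl)alane of 17 as its dimethylaluminium alkoxide (methyl on C6, aluminium on C5) | CC[Si](CC)(CC)OCC(=C)[C@H]([C@@H]1COC(C)(C)O1)[C@H]([C@H](O[Al](C)C)C/C(C)=C/[Al](C)C)[C@@H](C)CCC=C(C)C | intermediate (not isolated)
19 | (3R,4R,5R,7E)-3-[(4R)-2,2-dimethyl-1,3-dioxolan-4-yl]-7-methyl-4-[(2S)-6-methylhept-5-en-2-yl]-2-{[(triethylsilyl)oxy]methyl}undeca-1,7,10-trien-5-ol | CC[Si](CC)(CC)OCC(=C)[C@H]([C@@H]1COC(C)(C)O1)[C@H]([C@H](O)C/C(C)=C/CC=C)[C@@H](C)CCC=C(C)C | intermediate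
20 | (1R,3E,6E,8R,9R)-8-[(4R)-2,2-dimethyl-1,3-dioxolan-4-yl]-3-methyl-9-[(2S)-6-methylhept-5-en-2-yl]-7-{[(triethylsilyl)oxy]methyl}cyclonona-3,6-dien-1-ol | O[C@@H]1C/C(C)=C/C/C=C(/CO[Si](CC)(CC)CC)[C@H]([C@@H]2COC(C)(C)O2)[C@H]1[C@@H](C)CCC=C(C)C | intermediate
21 | (1R,3E,6E,8R,9R)-8-[(4R)-2,2-dimethyl-1,3-dioxolan-4-yl]-3-methyl-9-[(2S)-6-methylhept-5-en-2-yl]-7-{[(triethylsilyl)oxy]methyl}cyclonona-3,6-dien-1-yl acetate | CC(=O)O[C@@H]1C/C(C)=C/C/C=C(/CO[Si](CC)(CC)CC)[C@H]([C@@H]2COC(C)(C)O2)[C@H]1[C@@H](C)CCC=C(C)C | intermediate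
22 | (1E,4E,7R,8R,9R)-7-(acetyloxy)-9-[(4R)-2,2-dimethyl-1,3-dioxolan-4-yl]-5-methyl-8-[(2S)-6-methylhept-5-en-2-yl]cyclonona-1,4-diene-1-carbaldehyde | CC(=O)O[C@@H]1C/C(C)=C/C/C=C(/C=O)[C@H]([C@@H]2COC(C)(C)O2)[C@H]1[C@@H](C)CCC=C(C)C | intermediate
23 | (1R,2E,5E,8R,9R)-8-(acetyloxy)-6-methyl-9-[(2S)-6-methylhept-5-en-2-yl]cyclonona-2,5-diene-1,2-dicarbaldehyde | CC(=O)O[C@@H]1C/C(C)=C/C/C=C(/C=O)[C@H](C=O)[C@H]1[C@@H](C)CCC=C(C)C | target

**Step count**

Total step count: 15. Longest linear sequence: 13 steps (steps 1–3 and 6–15).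

**Steps most likely to fail**

Step 6 (Proposed new method). The boat, bicyclic transition state may be reached too slowly, so that the ketene acetal decomposes or the facial bias at C1 erodes at 150 °C. The fallback uses known chemistry, sets out from diol 5 and acid 6, and comes back at lactone 13. Carbodiimide mono-esterification of 5 with 6 gives (2E)-3-[(4R)-2,2-dimethyl-1,3-dioxolan-4-yl]-2-(hydroxymethyl)prop-2-en-1-yl (3S)-3,7-dimethyloct-6-enoate F1 (the less hindered arm is drawn; either arm serves). An Ireland–Claisen rearrangement through the usual acyclic chair (lithium diisopropylamide 2.2 equiv, Me3SiCl, THF, −78 °C to rt, acidic work-up) then gives (2R,3R)-3-[(4R)-2,2-dimethyl-1,3-dioxolan-4-yl]-4-(hydroxymethyl)-2-[(2S)-6-methylhept-5-en-2-yl]pent-4-enoic acid F2 as a mixture at C2. The same allylic stereocentre should direct the new bond. Acid-catalysed lactonisation and DBU equilibration return to 13.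

Step 12. Cross-metathesis oligomerisation may outrun closure of the strained nine-membered ring at the hindered 1,1-disubstituted alkene. The fallback cyclises at the ketone oxidation level, sets out from 19 and comes back at 20. Dess–Martin oxidation (NaHCO3 buffer) gives (3R,4R,7E)-3-[(4R)-2,2-dimethyl-1,3-dioxolan-4-yl]-7-methyl-4-[(2S)-6-methylhept-5-en-2-yl]-2-{[(triethylsilyl)oxy]methyl}undeca-1,7,10-trien-5-one F3. Its sp2 C8 removes one transannular interaction and any hydroxyl–ruthenium interaction. Ring-closing metathesis gives (3E,6E,8R,9R)-8-[(4R)-2,2-dimethyl-1,3-dioxolan-4-yl]-3-methyl-9-[(2S)-6-methylhept-5-en-2-yl]-7-{[(triethylsilyl)oxy]methyl}cyclonona-3,6-dien-1-one F4. Corey–Bakshi–Shibata reduction ((S)-Me-CBS oxazaborolidine, BH3·SMe2, expected to give the R carbinol by the usual large/small model) returns to 20.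

Step 10. Facial selectivity may be poor if the catalyst preference is mismatched with the α,β-branched aldehyde. The fallback sets the carbinol by reagent-controlled reduction, sets out from 16 and comes back at 17. Barbier propargylation (propargyl bromide, Zn, THF/aq. NH4Cl) gives (4RS,5R,6R)-6-[(4R)-2,2-dimethyl-1,3-dioxolan-4-yl]-5-[(2S)-6-methylhept-5-en-2-yl]-7-{[(triethylsilyl)oxy]methyl}oct-7-en-1-yn-4-ol F5. Buffered Dess–Martin oxidation gives (5R,6R)-6-[(4R)-2,2-dimethyl-1,3-dioxolan-4-yl]-5-[(2S)-6-methylhept-5-en-2-yl]-7-{[(triethylsilyl)oxy]methyl}oct-7-en-1-yn-4-one F6, which is reduced at once with (S)-Me-CBS oxazaborolidine and BH3·SMe2 to 17.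

**Further compounds**

F1 | step 6 | (2E)-3-[(4R)-2,2-dimethyl-1,3-dioxolan-4-yl]-2-(hydroxymethyl)prop-2-en-1-yl (3S)-3,7-dimethyloct-6-enoate | CC(C)=CCC[C@H](C)CC(=O)OC/C(CO)=C/[C@@H]1COC(C)(C)O1
F2 | step 6 | (2R,3R)-3-[(4R)-2,2-dimethyl-1,3-dioxolan-4-yl]-4-(hydroxymethyl)-2-[(2S)-6-methylhept-5-en-2-yl]pent-4-enoic acid | OCC(=C)[C@H]([C@@H]1COC(C)(C)O1)[C@H](C(=O)O)[C@@H](C)CCC=C(C)C
F3 | step 12 | (3R,4R,7E)-3-[(4R)-2,2-dimethyl-1,3-dioxolan-4-yl]-7-methyl-4-[(2S)-6-methylhept-5-en-2-yl]-2-{[(triethylsilyl)oxy]methyl}undeca-1,7,10-trien-5-one | CC[Si](CC)(CC)OCC(=C)[C@H]([C@@H]1COC(C)(C)O1)[C@H](C(=O)C/C(C)=C/CC=C)[C@@H](C)CCC=C(C)C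
F4 | step 12 | (3E,6E,8R,9R)-8-[(4R)-2,2-dimethyl-1,3-dioxolan-4-yl]-3-methyl-9-[(2S)-6-methylhept-5-en-2-yl]-7-{[(triethylsilyl)oxy]methyl}cyclonona-3,6-dien-1-one | O=C1C/C(C)=C/C/C=C(/CO[Si](CC)(CC)CC)[C@H]([C@@H]2COC(C)(C)O2)[C@H]1[C@@H](C)CCC=C(C)C
F5 | step 10 | (4RS,5R,6R)-6-[(4R)-2,2-dimethyl-1,3-dioxolan-4-yl]-5-[(2S)-6-methylhept-5-en-2-yl]-7-{[(triethylsilyl)oxy]methyl}oct-7-en-1-yn-4-ol | CC[Si](CC)(CC)OCC(=C)[C@H]([C@@H]1COC(C)(C)O1)[C@H](C(O)CC#C)[C@@H](C)CCC=C(C)C
F6 | step 10 | (5R,6R)-6-[(4R)-2,2-dimethyl-1,3-dioxolan-4-yl]-5-[(2S)-6-methylhept-5-en-2-yl]-7-{[(triethylsilyl)oxy]methyl}oct-7-en-1-yn-4-one | CC[Si](CC)(CC)OCC(=C)[C@H]([C@@H]1COC(C)(C)O1)[C@H](C(=O)CC#C)[C@@H](C)CCC=C(C)C
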